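## Retrosynthetic overview
1. The target comes from its (2R,3R)-3-hydroxy analogue by C3 deoxygenation in the last step. The C3–O carbon is bought in L-tartaric acid, is the only source of chirality, and dictates C2.
2. Ring C closes last. O1–C2 forms when the single free A-ring phenol opens a trans-4-aroyl-5-aryl-1,3-dioxolane under acid.
3. C2–C1′ forms by electrochemical Ni-catalysed decarboxylative arylation of the second tartrate carboxyl with a 6-iodochromene. The pyran ring D is made first, on that fragment.
4. C4–C4a forms by photo-Fries shift of a tartrate half-ester from the unhindered OH of 2-prenylphloroglucinol. The oxygen it vacates becomes O1, which fixes 6-prenyl rather than 8-prenyl.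
5. Ring order: A and B are bought as arenes, then D is formed, then C.

Assumption: L-tartaric acid acetonide diacid (4) and 4-iodoresorcinol (8) are bought as such. If only the dimethyl ester of 4 is in stock, add one LiOH saponification.

## Route

**Step 1**
Reactants: 1 phloroglucinol; 2 prenyl bromide
Product: 3, 2-(3-methylbut-2-enyl)benzene-1,3,5-triol
Conditions: KOH (1 equiv), H2O, 0 °C → rt; 1 in 3-fold excess, N2
Reagents that add atoms: prenyl bromide (2), CC(C)=CCBr
Why: Aqueous phenolate C-alkylation (C-prenylation); the three ring C–H are equivalent, so only one mono-C-prenyl product exists, and excess 1 suppresses polyalkylation; no stereocentre is formed.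

**Step 2**
Reactants: 3; 4 (4R,5R)-2,2-dimethyl-1,3-dioxolane-4,5-dicarboxylic acid
Product: 5, (4R,5R)-5-{[3,5-dihydroxy-4-(3-methylbut-2-enyl)phenoxy]carbonyl}-2,2-dimethyl-1,3-dioxolane-4-carboxylic acid
Conditions: EDC·HCl, DMAP (10 mol %), THF–CH2Cl2, −10 °C; 4 (2.5 equiv)
Reagents that add atoms: none beyond reactants 3 and 4
Why: Steglich-type esterification; the OH para to prenyl is the only one without an ortho substituent, so the hindered α-branched acyl donor goes there, excess C2-symmetric diacid stops the reaction at the half-ester, and both bought (R) centres are untouched.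

**Step 3**
Reactants: 5
Product: 6, the 3,5-bis(tert-butyldimethylsilyl) ether of 5 with the free acid retained, (4R,5R)
Conditions: TBSOTf (3.3 equiv), 2,6-lutidine, CH2Cl2, −78 → 0 °C; aq. citric acid work-up cleaves the silyl ester
Reagents that add atoms: TBSOTf, CC(C)(C)[Si](C)(C)OS(=O)(=O)C(F)(F)F
Why: Standard phenol silylation; the ester oxygen becomes the only oxygen unmasked next to the future ketone, so it alone can become O1, and the prenyl group can no longer cyclise onto its ortho oxygens under light or acid.

**Step 4**
Reactants: 6
Product: 7, (4R,5R)-5-[2,4-bis(TBSO)-6-hydroxy-3-(3-methylbut-2-enyl)benzoyl]-2,2-dimethyl-1,3-dioxolane-4-carboxylic acid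
Conditions: hν 254 nm, quartz flow coil, degassed cyclohexane (5 mM), 20 °C
Reagents that add atoms: none
Why: Photo-Fries rearrangement; ArO–C(O) homolysis and in-cage recombination at either of the two equivalent free ortho carbons (the para carbon carries prenyl) forms C4–C4a under neutral conditions that spare prenyl and acetonide, the σ-acyl radical keeps its α-stereocentre, and the chelated o-hydroxyaryl ketone product is photostable.

**Step 5**
Reactants: 8 4-iodoresorcinol; 9 3-methylbut-2-enal
Product: 10, 6-iodo-2,2-dimethyl-2H-chromen-7-ol
Conditions: ethylenediammonium diacetate (20 mol %), toluene, reflux, Dean–Stark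
Reagents that add atoms: 3-methylbut-2-enal (9), CC(C)=CC=O
Why: Knoevenagel-type condensation to an o-quinone methide followed by oxa-6π electrocyclisation; iodine blocks C4 and the less hindered C6 reacts, giving the linear chromene.

**Step 6**
Reactants: 10
Product: 11, tert-butyl[(6-iodo-2,2-dimethyl-2H-chromen-7-yl)oxy]dimethylsilane
Conditions: TBSCl, imidazole, DMF, rt
Reagents that add atoms: TBSCl, CC(C)(C)[Si](C)(C)Cl
Why: Routine silylation, so that no acidic O–H or phenoxide sits ortho to C–I during the cathodic Ni cycle; the group is removed together with the other silyl ethers.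

**Step 7**
Reactants: 7; 11
Product: 12, [2,4-bis(TBSO)-6-hydroxy-3-(3-methylbut-2-enyl)phenyl]{(4R,5S)-5-[7-(TBSO)-2,2-dimethyl-2H-chromen-6-yl]-2,2-dimethyl-1,3-dioxolan-4-yl}methanone (trans)
Conditions: N-hydroxyphthalimide, DIC, DMAP (cat.), CH2Cl2, rt; solvent swap; 11 (1.5 equiv), NiCl2·6H2O (20 mol %), 2,2′-bipyridine (20 mol %), AgNO3 (0.5 equiv), NMP, Mg(+)|RVC(−), 12 mA, 2.5 F/mol, rt (redox-active ester not isolated)
Reagents that add atoms: none beyond 11, which supplies the aryl group
Why: Ni-electrocatalytic decarboxylative C(sp3)–C(sp2) coupling of a redox-active ester; the dioxolan-4-yl radical is captured by Ar–Ni anti to the aroyl group (trans, new centre 5S), the bought centre next to the ketone is untouched, and the all-reductive medium suits both electron-rich arenes.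

**Step 8**
Reactants: 12
Product: 13, (2R,3R)-3,5,7-trihydroxy-2-(7-hydroxy-2,2-dimethyl-2H-chromen-6-yl)-6-(3-methylbut-2-enyl)chroman-4-one (2,3-trans)
Conditions: CSA (10 mol %), CH2Cl2, 0 °C; then Et3N·3HF, THF, rt (one pot)
Reagents that add atoms: none
Why: Proposed new method: an acid-triggered "acetonide-to-pyranone" transposition in which protonation ionises the donor-activated benzylic C2–O ketal bond, the only free phenol captures the p-alkoxybenzyl cation 6-exo from the rear of the departing oxygen, and the resulting C3 hemiketal expels acetone, so that backside attack on the trans-dioxolane and reversible ionisation both lead to the diequatorial 2,3-trans product and the bought C3 centre sets (2R); the closest known reaction type is cyclisation of chalcone epoxides or α-hydroxy-β-leaving-group dihydrochalcones to trans-dihydroflavonols, and fluoride then removes the three silyl ethers.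

**Step 9**
Reactants: 13
Product: 14, (2S)-5,7-dihydroxy-2-(7-hydroxy-2,2-dimethyl-2H-chromen-6-yl)-6-(3-methylbut-2-enyl)chroman-4-one
Conditions: SmI2 (2.5 equiv), THF–MeOH (10:1), −78 °C, 10 min; aq. NH4Cl quench at −78 °C
Reagents that add atoms: none
Why: SmI2 α-deoxygenation of an α-hydroxy aryl ketone (ketyl, loss of Sm-bound hydroxide, C3 protonation of the Sm enolate); C2 is not involved and only its descriptor changes from R to S, while low temperature plus MeOH and phenolic protons outrun retro-oxa-Michael opening.

## Compound list
1 | phloroglucinol | Oc1cc(O)cc(O)c1 | starting material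
2 | prenyl bromide | CC(C)=CCBr | starting material
3 | 2-prenylphloroglucinol | CC(C)=CCc1c(O)cc(O)cc1O | intermediate
4 | (4R,5R)-2,2-dimethyl-1,3-dioxolane-4,5-dicarboxylic acid | OC(=O)[C@@H]1OC(C)(C)O[C@H]1C(O)=O | starting material (chiral)
5 | aryl half-ester acid | CC(C)=CCc1c(O)cc(OC(=O)[C@@H]2OC(C)(C)O[C@H]2C(O)=O)cc1O | intermediate
6 | bis-TBS half-ester acid | CC(C)=CCc1c(O[Si](C)(C)C(C)(C)C)cc(OC(=O)[C@@H]2OC(C)(C)O[C@H]2C(O)=O)cc1O[Si](C)(C)C(C)(C)C | intermediate
7 | photo-Fries keto acid | CC(C)=CCc1c(O[Si](C)(C)C(C)(C)C)cc(O)c(C(=O)[C@@H]2OC(C)(C)O[C@H]2C(O)=O)c1O[Si](C)(C)C(C)(C)C | intermediate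
8 | 4-iodoresorcinol | Oc1ccc(I)c(O)c1 | starting material
9 | 3-methylbut-2-enal | CC(C)=CC=O | starting material
10 | 6-iodo-2,2-dimethyl-2H-chromen-7-ol | CC1(C)C=Cc2cc(I)c(O)cc2O1 | intermediate
11 | TBS ether of 10 | CC1(C)C=Cc2cc(I)c(O[Si](C)(C)C(C)(C)C)cc2O1 | intermediate
12 | trans-(4R,5S)-4-aroyl-5-aryl-dioxolane | CC(C)=CCc1c(O[Si](C)(C)C(C)(C)C)cc(O)c(C(=O)[C@@H]2OC(C)(C)O[C@H]2c3cc4C=CC(C)(C)Oc4cc3O[Si](C)(C)C(C)(C)C)c1O[Si](C)(C)C(C)(C)C | intermediate
13 | (2R,3R)-dihydroflavonol | CC(C)=CCc1c(O)cc2c(c1O)C(=O)[C@H](O)[C@@H](c1cc3c(cc1O)OC(C)(C)C=C3)O2 | intermediate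
14 | (2S)-5,7-dihydroxy-2-(7-hydroxy-2,2-dimethyl-2H-chromen-6-yl)-6-(3-methylbut-2-enyl)chroman-4-one | CC(C)=CCc1c(O)cc2c(c1O)C(=O)C[C@@H](c1cc3c(cc1O)OC(C)(C)C=C3)O2 | target

## Summary
Total steps: 9. Longest linear sequence: 7 (steps 1, 2, 3, 4, 7, 8, 9).

**Steps most likely to fail**
1. **Step 7.** The aryl iodide is hindered and electron-rich, and the radical is a secondary α-oxy radical.
   - Protodecarboxylation is possible.
   - A degenerate 1,2-aroyl shift in the radical would erode ee.
   - Fallback: make this bond first, on the simple monomethyl ester of 4. Couple its redox-active ester with the arylzinc from 11 (thermal Ni-catalysed decarboxylative Negishi coupling; an ester neighbour does not migrate). Then saponify, esterify onto 3, silylate, and run the photo-Fries last in an aprotic solvent.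
2. **Step 8 (new).**
   - Possible side reactions are a pinacol-type hydride shift to the 1,2-diketone, acid damage to the chromene, and desilylation before closure.
   - Fallback (known chemistry): hydrolyse the acetonide with aq. AcOH to the diol. Then close ring C by intramolecular Mitsunobu etherification with inversion at the benzylic carbinol. Alternatively, exchange the benzylic OH for SBn and cyclise with AgBF4. Both are established routes to trans-dihydroflavonols.
3. **Step 9.**
   - The Sm enolate may open to the chalcone, which would racemise C2, or the ketone may over-reduce.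
   - Fallback: omit the fluoride in step 8 and make the 3-O-thiocarbonylimidazolide of the silylated dihydroflavonol. Run a neutral Barton–McCombie deoxygenation with (TMS)3SiH/AIBN, which involves no enolate, and finish with Et3N·3HF.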